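**Retrosynthetic overview**
- Target ⇐ global hydrogenolysis; the upper pyran ring C is closed last through the C4–C4a bond, by nickel capture of a C4 benzylic radical with the ring-A aryl iodide, which also sets C4.
- Upper O1–C2 ⇐ SN2 opening of a trans-epoxide by the ring-A iodophenol (sets 2,3-trans); the epoxide ⇐ Juliá–Colonna epoxidation of a chalcone made by aldol condensation on a 6-acetyl lower unit.
- Lower pyran ring C' ⇐ Mitsunobu etherification of a symmetric 4-acetyl-3,5-dialkoxyphenol with an erythro epoxy alcohol, then 6-endo epoxy–arene cyclisation (2,3-cis); the acetyl carbonyl carbon is the later C4, so the 4→6 link is fixed by symmetry.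
- Building blocks: the ring-B aldehyde (used for both units) from p-cresol; the phloroglucinol ring from resorcinol by ortho-lithiation/acetylation and C–H borylation/oxidation; ring A from 3-(benzyloxy)phenol.
- Ring order: lower pyran ring C' (step 10), then upper pyran ring C (step 15); all benzene rings come from the starting materials.

Assumption: the SMILES is read as (2R,3S,4S) in the upper unit and (2'R,3'R) in the lower unit, i.e. robinetinidol-(4α→6)-epigallocatechin; flavan numbering is used, primes mark the lower unit.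

Abbreviations: Bn = benzyl; PMB = 4-methoxybenzyl; ArB = 3,4,5-tris(benzyloxy)phenyl; Chr = (2R,3R)-3-hydroxy-5,7-bis(PMB-oxy)-2-ArB-3,4-dihydro-2H-chromen-6-yl.

**Route**

Step 1
Reactants: 1 4-methylphenol (p-cresol)
Product: 4 3,5-dibromo-4-hydroxybenzaldehyde, via 2,6-dibromo-4-methylphenol 2 (not isolated), via 2,6-dibromo-4-(dibromomethyl)phenol 3 (not isolated)
Conditions: Br2 (2 equiv), o-dichlorobenzene, 35 °C; Br2 (2 equiv), 150 °C; then H2O, 100 °C
Reagents that add atoms: bromine, BrBr; water, O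
Why: Electrophilic bromination of both positions ortho to the phenol, then free-radical side-chain dibromination and hydrolysis of the benzal bromide give the aldehyde (the technical p-cresol route to this compound), with no stereocentre involved.

Step 2
Reactants: 4 3,5-dibromo-4-hydroxybenzaldehyde
Product: 5 3,4,5-trihydroxybenzaldehyde
Conditions: NaOH (8 equiv), CuCl (10 mol %), H2O, 100 °C, argon; then HCl to pH 2
Reagents that add atoms: sodium hydroxide, [Na+].[OH-]
Why: Copper-catalysed Ullmann-type hydroxylation of the two aryl bromides ortho to the phenoxide (as in the classical conversion of 5-bromovanillin into 5-hydroxyvanillin) works because the phenoxide protects the aldehyde from Cannizzaro reaction and air is excluded.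

Step 3
Reactants: 5 3,4,5-trihydroxybenzaldehyde
Product: 6 3,4,5-tris(benzyloxy)benzaldehyde
Conditions: BnBr (3.3 equiv), K2CO3, DMF, 60 °C
Reagents that add atoms: benzyl bromide, BrCc1ccccc1
Why: Williamson etherification of the three phenols gives the ring-B aldehyde that serves both flavan units.

Step 4
Reactants: 6 3,4,5-tris(benzyloxy)benzaldehyde; 7 vinylmagnesium bromide
Product: 8 rac-1-[3,4,5-tris(benzyloxy)phenyl]prop-2-en-1-ol
Conditions: THF, −78 °C to 0 °C; aqueous work-up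
Reagents that add atoms: none
Why: Grignard 1,2-addition gives the racemic secondary allylic alcohol needed for kinetic resolution.

Step 5
Reactants: 8 rac-1-[3,4,5-tris(benzyloxy)phenyl]prop-2-en-1-ol
Product: 9 (S)-[(R)-oxiran-2-yl][3,4,5-tris(benzyloxy)phenyl]methanol (erythro)
Conditions: Ti(OiPr)4 (10 mol %), diisopropyl L-(+)-tartrate (15 mol %), t-BuOOH (0.45 equiv), 4 Å MS, CH2Cl2, −20 °C; the unreacted S alcohol is recovered
Reagents that add atoms: tert-butyl hydroperoxide, CC(C)(C)OO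
Why: In this Sharpless kinetic resolution the L-(+)-tartrate catalyst epoxidises the R alcohol much faster than the S alcohol and gives the erythro epoxy alcohol, so the catalyst sets both the carbinol centre and the epoxide carbon (R, the later C3').

Step 6
Reactants: 10 resorcinol
Product: 11 1,3-bis[(4-methoxybenzyl)oxy]benzene
Conditions: PMBCl (2.2 equiv), K2CO3, DMF, 60 °C
Reagents that add atoms: 4-methoxybenzyl chloride, COc1ccc(CCl)cc1
Why: Williamson etherification installs PMB ethers, chosen because every C–H of their 1,4-disubstituted rings has an ortho substituent and is therefore inert in the borylation of step 8.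

Step 7
Reactants: 11 1,3-bis[(4-methoxybenzyl)oxy]benzene; 12 N-methoxy-N-methylacetamide
Product: 14 1-{2,6-bis[(4-methoxybenzyl)oxy]phenyl}ethanone, via aryllithium 13 (not isolated)
Conditions: n-BuLi (1.1 equiv), THF, 0 °C to rt; then 12, −78 °C to 0 °C; aqueous work-up
Reagents that add atoms: none
Why: Directed ortho-lithiation occurs between the two alkoxy groups and acylation with the Weinreb amide stops at the ketone, joining the later C6' to the carbonyl carbon that becomes C4 of the upper unit.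

Step 8
Reactants: 14 1-{2,6-bis[(4-methoxybenzyl)oxy]phenyl}ethanone
Product: 16 1-{4-hydroxy-2,6-bis[(4-methoxybenzyl)oxy]phenyl}ethanone, via arylboronate 15 (not isolated)
Conditions: [Ir(OMe)(cod)]2 (1.5 mol %), 4,4'-di-tert-butyl-2,2'-bipyridine (3 mol %), B2pin2 (0.8 equiv), THF, 80 °C; then KHSO5 (Oxone), acetone/H2O, rt
Reagents that add atoms: potassium peroxymonosulfate, [K+].[O-]S(=O)(=O)OO (the new oxygen); bis(pinacolato)diboron, CC1(C)OB(OC1(C)C)B1OC(C)(C)C(C)(C)O1 (boron of 15 only)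
Why: Sterically controlled iridium-catalysed C–H borylation takes place only at the one arene C–H with no ortho substituent (para to the acetyl group) and oxidation of the C–B bond gives the symmetric phenol.

Step 9
Reactants: 16 1-{4-hydroxy-2,6-bis[(4-methoxybenzyl)oxy]phenyl}ethanone; 9 (S)-[(R)-oxiran-2-yl][3,4,5-tris(benzyloxy)phenyl]methanol
Product: 17 1-{4-[(R)-[(R)-oxiran-2-yl](ArB)methoxy]-2,6-bis(PMB-oxy)phenyl}ethanone
Conditions: PPh3, diisopropyl azodicarboxylate, THF, 0 °C to rt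
Reagents that add atoms: none
Why: Mitsunobu etherification with the acidic 4-acylphenol proceeds by SN2 inversion at the benzylic carbinol (S to R), turning the erythro epoxy alcohol into the threo ether that corresponds to a 2,3-cis chroman, while the epoxide centre is untouched.

Step 10
Reactants: 17 1-{4-[(R)-[(R)-oxiran-2-yl](ArB)methoxy]-2,6-bis(PMB-oxy)phenyl}ethanone
Product: 18 1-[(2R,3R)-3-hydroxy-5,7-bis(PMB-oxy)-2-ArB-3,4-dihydro-2H-chromen-6-yl]ethanone (Chr–COCH3)
Conditions: AuCl3 (5 mol %), AgOSO2CF3 (15 mol %), CH2Cl2, 0 °C to rt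
Reagents that add atoms: none
Why: Intramolecular Friedel–Crafts epoxy–arene cyclisation (6-endo, at the terminal epoxide carbon) closes ring C' without touching either stereocentre, and because the two positions ortho to the ether oxygen are equivalent only the 6-acetyl chroman (later 4→6 link) can form.

Step 11
Reactants: 18 Chr–COCH3; 6 3,4,5-tris(benzyloxy)benzaldehyde
Product: 19 (E)-1-Chr-3-ArB-prop-2-en-1-one
Conditions: KOH (aq), EtOH/THF, rt
Reagents that add atoms: none
Why: Claisen–Schmidt aldol condensation of the hindered methyl ketone with the non-enolisable aldehyde gives the E-enone, as is usual for 2,4,6-trialkoxyacetophenones.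

Step 12
Reactants: 19 (E)-1-Chr-3-ArB-prop-2-en-1-one
Product: 20 Chr-[(2R,3S)-3-ArB-oxiran-2-yl]methanone
Conditions: poly-L-leucine, urea–H2O2, DBU, THF, rt
Reagents that add atoms: hydrogen peroxide (as urea adduct), OO
Why: Juliá–Colonna nucleophilic epoxidation with poly-L-leucine gives the (2R,3S)-trans-epoxy ketone as it does for chalcone itself, setting the later C3 and (before inversion) C2 under catalyst control, and any minor isomer is a diastereomer that can be removed by chromatography.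

Step 13
Reactants: 21 3-(benzyloxy)phenol
Product: 22 5-(benzyloxy)-2-iodophenol
Conditions: I2, NaHCO3, THF/H2O, 0 °C
Reagents that add atoms: iodine, II
Why: Electrophilic iodination of the phenoxide goes ortho to the hydroxyl and para to the benzyloxy group, the doubly activated and less hindered position.

Step 14
Reactants: 20 Chr-[(2R,3S)-3-ArB-oxiran-2-yl]methanone; 22 5-(benzyloxy)-2-iodophenol
Product: 24 (1RS,2S,3R)-3-[5-(benzyloxy)-2-iodophenoxy]-1-Chr-3-ArB-propane-1,2-diol, via C4-epimeric epoxy alcohol 23 (not isolated)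
Conditions: NaBH4, THF/EtOH, 0 °C; then 22, 2 M aq. NaOH, dioxane, 75 °C
Reagents that add atoms: none
Why: Borohydride reduction gives the epoxy alcohol (its carbinol configuration is irrelevant because that carbon becomes a radical in step 15) and the phenoxide then opens the epoxide by SN2 attack at the benzylic carbon with inversion (S to R), giving the erythro O1–C2/C3–OH relationship that is 2,3-trans in the chroman.

Step 15
Reactants: 24 (1RS,2S,3R)-3-[5-(benzyloxy)-2-iodophenoxy]-1-Chr-3-ArB-propane-1,2-diol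
Product: 25 (2R,3S,4S)-7-(benzyloxy)-4-Chr-2-ArB-3,4-dihydro-2H-chromen-3-ol
Conditions: NiBr2(dme) (15 mol %), 4,4'-di-tert-butyl-2,2'-bipyridine (18 mol %), TiCl4(2,4,6-collidine) (3 equiv), 2,4,6-collidine (3 equiv), Mn powder (6 equiv), THF (0.01 M), 25 °C
Reagents that add atoms: none
Why: Proposed new method: the titanium alkoxide of the benzylic C4 carbinol undergoes C–O homolysis under low-valent (trivalent) titanium to give a C4 benzylic radical (both C4 epimers converge) while zerovalent nickel inserts into the aryl–iodine bond, the tethered aryl–nickel captures the radical, and reductive elimination from trivalent nickel forms the C4–C4a bond and ring C through a chair-like transition state with the 2-aryl group, the C3 titanium alkoxide and the bulky C4 aryl group all equatorial, so C4 is set 3,4-trans (4S); the closest known reaction type is the nickel-catalysed, titanium-assisted cross-electrophile coupling of benzylic alcohols (and of aryl epoxides) with aryl halides, here run intramolecularly.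

Step 16
Reactants: 25 (2R,3S,4S)-7-(benzyloxy)-4-Chr-2-ArB-3,4-dihydro-2H-chromen-3-ol
Product: 26 (2R,3S,4S)-2-(3,4,5-trihydroxyphenyl)-4-[(2R,3R)-3,5,7-trihydroxy-2-(3,4,5-trihydroxyphenyl)-3,4-dihydro-2H-chromen-6-yl]-3,4-dihydro-2H-chromene-3,7-diol (CNP0311915.2)
Conditions: H2 (1 atm), Pd(OH)2/C, THF/MeOH, rt, argon work-up
Reagents that add atoms: none
Why: Catalytic hydrogenolysis removes the seven benzyl and two 4-methoxybenzyl aryl ethers in one operation, while the ring C–O and C4–aryl bonds of the flavan skeleton survive as in standard proanthocyanidin deprotections.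

**Compound list**
1 | 4-methylphenol (p-cresol) | Cc1ccc(O)cc1 | starting material
2 | 2,6-dibromo-4-methylphenol | Cc1cc(Br)c(O)c(Br)c1 | intermediate
3 | 2,6-dibromo-4-(dibromomethyl)phenol | BrC(Br)c1cc(Br)c(O)c(Br)c1 | intermediate
4 | 3,5-dibromo-4-hydroxybenzaldehyde | O=Cc1cc(Br)c(O)c(Br)c1 | intermediate
5 | 3,4,5-trihydroxybenzaldehyde | O=Cc1cc(O)c(O)c(O)c1 | intermediate
6 | 3,4,5-tris(benzyloxy)benzaldehyde | O=Cc1cc(OCc2ccccc2)c(OCc2ccccc2)c(OCc2ccccc2)c1 | intermediate
7 | vinylmagnesium bromide | C=C[Mg]Br | starting material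
8 | rac-1-[3,4,5-tris(benzyloxy)phenyl]prop-2-en-1-ol | C=CC(O)c1cc(OCc2ccccc2)c(OCc2ccccc2)c(OCc2ccccc2)c1 | intermediate
9 | (S)-[(R)-oxiran-2-yl][3,4,5-tris(benzyloxy)phenyl]methanol | O[C@@H](c1cc(OCc2ccccc2)c(OCc2ccccc2)c(OCc2ccccc2)c1)[C@H]1CO1 | intermediate
10 | resorcinol | Oc1cccc(O)c1 | starting material
11 | 1,3-bis[(4-methoxybenzyl)oxy]benzene | COc1ccc(COc2cccc(OCc3ccc(OC)cc3)c2)cc1 | intermediate
12 | N-methoxy-N-methylacetamide | CC(=O)N(C)OC | starting material
13 | {2,6-bis[(4-methoxybenzyl)oxy]phenyl}lithium | [Li]c1c(OCc2ccc(OC)cc2)cccc1OCc1ccc(OC)cc1 | intermediate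
14 | 1-{2,6-bis[(4-methoxybenzyl)oxy]phenyl}ethanone | CC(=O)c1c(OCc2ccc(OC)cc2)cccc1OCc1ccc(OC)cc1 | intermediate
15 | 1-{2,6-bis[(4-methoxybenzyl)oxy]-4-(4,4,5,5-tetramethyl-1,3,2-dioxaborolan-2-yl)phenyl}ethanone | CC(=O)c1c(OCc2ccc(OC)cc2)cc(B2OC(C)(C)C(C)(C)O2)cc1OCc1ccc(OC)cc1 | intermediate
16 | 1-{4-hydroxy-2,6-bis[(4-methoxybenzyl)oxy]phenyl}ethanone | CC(=O)c1c(OCc2ccc(OC)cc2)cc(O)cc1OCc1ccc(OC)cc1 | intermediate
17 | 1-{4-[(R)-[(R)-oxiran-2-yl](ArB)methoxy]-2,6-bis(PMB-oxy)phenyl}ethanone | CC(=O)c1c(OCc2ccc(OC)cc2)cc(O[C@H](c2cc(OCc3ccccc3)c(OCc3ccccc3)c(OCc3ccccc3)c2)[C@H]2CO2)cc1OCc1ccc(OC)cc1 | intermediate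
18 | 1-[(2R,3R)-3-hydroxy-5,7-bis(PMB-oxy)-2-ArB-3,4-dihydro-2H-chromen-6-yl]ethanone | CC(=O)c1c(OCc2ccc(OC)cc2)cc2c(c1OCc1ccc(OC)cc1)C[C@@H](O)[C@@H](c1cc(OCc3ccccc3)c(OCc3ccccc3)c(OCc3ccccc3)c1)O2 | intermediate
19 | (E)-1-Chr-3-ArB-prop-2-en-1-one | O=C(/C=C/c1cc(OCc2ccccc2)c(OCc2ccccc2)c(OCc2ccccc2)c1)c1c(OCc2ccc(OC)cc2)cc2c(c1OCc1ccc(OC)cc1)C[C@@H](O)[C@@H](c1cc(OCc3ccccc3)c(OCc3ccccc3)c(OCc3ccccc3)c1)O2 | intermediate
20 | Chr-[(2R,3S)-3-ArB-oxiran-2-yl]methanone | O=C([C@@H]1O[C@H]1c1cc(OCc2ccccc2)c(OCc2ccccc2)c(OCc2ccccc2)c1)c1c(OCc2ccc(OC)cc2)cc2c(c1OCc1ccc(OC)cc1)C[C@@H](O)[C@@H](c1cc(OCc3ccccc3)c(OCc3ccccc3)c(OCc3ccccc3)c1)O2 | intermediate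
21 | 3-(benzyloxy)phenol | Oc1cccc(OCc2ccccc2)c1 | starting material
22 | 5-(benzyloxy)-2-iodophenol | Oc1cc(OCc2ccccc2)ccc1I | intermediate
23 | Chr-[(2S,3S)-3-ArB-oxiran-2-yl]methanol (both carbinol epimers) | OC([C@@H]1O[C@H]1c1cc(OCc2ccccc2)c(OCc2ccccc2)c(OCc2ccccc2)c1)c1c(OCc2ccc(OC)cc2)cc2c(c1OCc1ccc(OC)cc1)C[C@@H](O)[C@@H](c1cc(OCc3ccccc3)c(OCc3ccccc3)c(OCc3ccccc3)c1)O2 | intermediate
24 | (1RS,2S,3R)-3-[5-(benzyloxy)-2-iodophenoxy]-1-Chr-3-ArB-propane-1,2-diol | OC([C@H](O)[C@H](Oc1cc(OCc2ccccc2)ccc1I)c1cc(OCc2ccccc2)c(OCc2ccccc2)c(OCc2ccccc2)c1)c1c(OCc2ccc(OC)cc2)cc2c(c1OCc1ccc(OC)cc1)C[C@@H](O)[C@@H](c1cc(OCc3ccccc3)c(OCc3ccccc3)c(OCc3ccccc3)c1)O2 | intermediate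
25 | (2R,3S,4S)-7-(benzyloxy)-4-Chr-2-ArB-3,4-dihydro-2H-chromen-3-ol | C(Oc1ccc2c(c1)O[C@H](c1cc(OCc3ccccc3)c(OCc3ccccc3)c(OCc3ccccc3)c1)[C@@H](O)[C@@H]2c1c(OCc2ccc(OC)cc2)cc2c(c1OCc1ccc(OC)cc1)C[C@@H](O)[C@@H](c1cc(OCc3ccccc3)c(OCc3ccccc3)c(OCc3ccccc3)c1)O2)c1ccccc1 | intermediate
26 | robinetinidol-(4α→6)-epigallocatechin (CNP0311915.2) | Oc1ccc2c(c1)O[C@H](c1cc(O)c(O)c(O)c1)[C@@H](O)[C@@H]2c1c(O)cc2c(c1O)C[C@@H](O)[C@@H](c1cc(O)c(O)c(O)c1)O2 | target

**Step count and risk**

Total step count: 16. Longest linear sequence: 12 steps (1, 2, 3, 4, 5, 9, 10, 11, 12, 14, 15, 16).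

The three steps most likely to fail:

Step 15 (radical ring closure). Risks are deoxygenation to the alkene, simple reduction at C4, or Lewis-acid damage to the PMB ethers. The fallback closes ring C by a cationic Friedel–Crafts cyclisation instead. It sets out from 20 and 21: the step-14 conditions with 21 in place of 22 give, through 23, the iodine-free ether (1RS,2S,3R)-3-[3-(benzyloxy)phenoxy]-1-Chr-3-ArB-propane-1,2-diol F1. Pyridinium p-toluenesulfonate (10 mol %) in CH2Cl2/hexafluoroisopropanol at 0 °C then ionises the C4 carbinol, which is strongly activated by the trioxygenated ring. The benzylic cation is trapped by ring A para to its benzyloxy group, with the C4 aryl group equatorial, and the route is rejoined at 25.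

Step 10 (epoxy–arene cyclisation). Risks are 5-exo opening and acid damage to the PMB ethers or the benzylic aryl ether. The fallback replaces the Lewis-acid cyclisation by a reductive nickel coupling. It sets out from 16: N-iodosuccinimide (1 equiv, CH2Cl2, 0 °C) gives 1-{4-hydroxy-3-iodo-2,6-bis[(4-methoxybenzyl)oxy]phenyl}ethanone F2, and Mitsunobu etherification with 9 as in step 9 gives 1-{3-iodo-4-[(R)-[(R)-oxiran-2-yl](ArB)methoxy]-2,6-bis(PMB-oxy)phenyl}ethanone F3. Treatment with NiBr2(dme), 4,4'-di-tert-butyl-2,2'-bipyridine, NaI and Zn in N,N-dimethylacetamide opens the epoxide at its CH2 terminus via the iodohydrin. Its primary radical is captured by the aryl–nickel formed from zerovalent nickel and the aryl iodide, and the route is rejoined at 18.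

Step 9 (Mitsunobu at an electron-rich benzylic carbinol). The risk is partial SN1 character and loss of configuration at C2'. The fallback forms the aryl–oxygen bond with retention and corrects C3' afterwards. It sets out from 8 (the S enantiomer left over from step 5) and from 15 (isolated by leaving out the Oxone stage). Sharpless epoxidation of the S alcohol with diisopropyl D-(−)-tartrate gives (R)-[(S)-oxiran-2-yl][3,4,5-tris(benzyloxy)phenyl]methanol F4. Chan–Lam O-arylation with 15 (Cu(OAc)2, pyridine, 4 Å MS, air) gives 1-{4-[(R)-[(S)-oxiran-2-yl](ArB)methoxy]-2,6-bis(PMB-oxy)phenyl}ethanone F5. Cyclisation as in step 10 gives the 2,3-trans chromanol 1-[(2R,3S)-3-hydroxy-5,7-bis(PMB-oxy)-2-ArB-3,4-dihydro-2H-chromen-6-yl]ethanone F6. Dess–Martin oxidation gives 1-[(2R)-3-oxo-5,7-bis(PMB-oxy)-2-ArB-3,4-dihydro-2H-chromen-6-yl]ethanone F7, and LiBH(s-Bu)3 at −78 °C delivers hydride anti to the 2-aryl group to give the 2,3-cis alcohol, rejoining the route at 18.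

Further compounds
F1 | step 15 | (1RS,2S,3R)-3-[3-(benzyloxy)phenoxy]-1-Chr-3-ArB-propane-1,2-diol | OC([C@H](O)[C@H](Oc1cccc(OCc2ccccc2)c1)c1cc(OCc2ccccc2)c(OCc2ccccc2)c(OCc2ccccc2)c1)c1c(OCc2ccc(OC)cc2)cc2c(c1OCc1ccc(OC)cc1)C[C@@H](O)[C@@H](c1cc(OCc3ccccc3)c(OCc3ccccc3)c(OCc3ccccc3)c1)O2
F2 | step 10 | 1-{4-hydroxy-3-iodo-2,6-bis[(4-methoxybenzyl)oxy]phenyl}ethanone | CC(=O)c1c(OCc2ccc(OC)cc2)cc(O)c(I)c1OCc1ccc(OC)cc1
F3 | step 10 | 1-{3-iodo-4-[(R)-[(R)-oxiran-2-yl](ArB)methoxy]-2,6-bis(PMB-oxy)phenyl}ethanone | CC(=O)c1c(OCc2ccc(OC)cc2)cc(O[C@H](c2cc(OCc3ccccc3)c(OCc3ccccc3)c(OCc3ccccc3)c2)[C@H]2CO2)c(I)c1OCc1ccc(OC)cc1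
F4 | step 9 | (R)-[(S)-oxiran-2-yl][3,4,5-tris(benzyloxy)phenyl]methanol | O[C@H](c1cc(OCc2ccccc2)c(OCc2ccccc2)c(OCc2ccccc2)c1)[C@@H]1CO1
F5 | step 9 | 1-{4-[(R)-[(S)-oxiran-2-yl](ArB)methoxy]-2,6-bis(PMB-oxy)phenyl}ethanone | CC(=O)c1c(OCc2ccc(OC)cc2)cc(O[C@H](c2cc(OCc3ccccc3)c(OCc3ccccc3)c(OCc3ccccc3)c2)[C@@H]2CO2)cc1OCc1ccc(OC)cc1
F6 | step 9 | 1-[(2R,3S)-3-hydroxy-5,7-bis(PMB-oxy)-2-ArB-3,4-dihydro-2H-chromen-6-yl]ethanone | CC(=O)c1c(OCc2ccc(OC)cc2)cc2c(c1OCc1ccc(OC)cc1)C[C@H](O)[C@@H](c1cc(OCc3ccccc3)c(OCc3ccccc3)c(OCc3ccccc3)c1)O2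
F7 | step 9 | 1-[(2R)-3-oxo-5,7-bis(PMB-oxy)-2-ArB-3,4-dihydro-2H-chromen-6-yl]ethanone | CC(=O)c1c(OCc2ccc(OC)cc2)cc2c(c1OCc1ccc(OC)cc1)CC(=O)[C@@H](c1cc(OCc3ccccc3)c(OCc3ccccc3)c(OCc3ccccc3)c1)O2
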